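**The ratio.** The ratio of other capture product to target climbed through the maple flask, so I followed it as a share: other capture product in the sum of the two.

| flask | starting material | first nucleophile | second nucleophile | protic impurity | remark | time |
|---|---|---|---|---|---|---|
| maple | 1 M | 1.1 M | 1 M | 0.50 M | the very flask that is asked about, followed so far |  |
| ash | 1 M | 2.2 M | 1 M | 0.50 M | run made earlier |  |
| flask | 1.0 M | 1.10 M | 1.00 M | 0.500 M |  | 15 d |

| run | time / d | other capture product / % | target / % |
|---|---|---|---|
| maple | 0.208 | 0.2 | 1.5 |
| maple | 0.333 | 2.2 | 2.4 |
| maple | 0.625 | 2.5 | 3.6 |
| maple | 1.04 | 5.7 | 4.4 |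
| maple | 1.67 | 5.5 | 3.9 |
| maple | 2.50 | 9.0 | 2.7 |
| ash | 0.500 | 1.2 | 2.1 |
| ash | 0.833 | 2.8 | 2.9 |
| ash | 1.25 | 4.3 | 2.4 |
| ash | 2.00 | 4.9 | 1.8 |
| ash | 4.00 | 7.7 | 0.6 |
| ash | 6.00 | 9.1 | 1.3 |

(standard deviation of a reading: 0.5 percentage points)

- share of other capture product in other capture product plus target at 5.0 h
- share of other capture product in other capture product plus target at 40 h
- share of other capture product in other capture product plus target at 15 d

- the numbers in the tables scatter by 0.5 percentage points (one standard deviation)

**Early end.** First I imagined a flask that lost no target, where the share stays at the ratio in which the two products are born. I summed the first three maple readings of each product to blunt the scatter, and read 39.5 %.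

**Late end.** Then I imagined a flask past its peak, with both products hanging on one dying feed. Maple target fell from 4.4 % to 2.7 % between 1.04 d and 2.50 d. This gave 0.334 d⁻¹, my tail constant, the pseudo-first-order rate at which target falls past its peak. I assumed that this tail was also the fall of the feed, and the ash run could not test that: its target readings went from 0.6 % up to 1.3 % late in the run, with a scatter of 0.5 percentage points. On that assumption I reckoned 0.662 % of the maple feed remaining at 15 d. Scaled from its last maple reading, I reckoned other capture product heading for 15.9 % and target at 0.0413 %, a share of 99.7 %.

**Joining them.** I expected the maple flask near the first estimate, itself a scattered reading and no bound, at 5.0 h, which is far shorter than the inverse constant, and near the second at 15 d, which is longer. At 40 h I set the reckoned other capture product beside the target reading, 3.9 %, and got 63.5 %.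

**Forecast.** The forecast gave 28 %, 63 % and 93 %, saying that by the end “many decay lifetimes have passed”, and my reckoning stood higher at both ends.

**Result.** The maple flask gave 37.7 %, 64.9 % and 99.5 %.

    first nucleophile + intermediate → target (k = 0.0140 L mol⁻¹ s⁻¹)
    intermediate → solvolysis product (k = 0.0170 s⁻¹)
    starting material → intermediate (k = 3.00 × 10⁻⁶ s⁻¹)
    second nucleophile + intermediate → other capture product (k = 0.00760 L mol⁻¹ s⁻¹)
    first nucleophile + target → over-reaction product (k = 2.10 × 10⁻⁵ L mol⁻¹ s⁻¹)
    starting material + protic impurity → quenched substrate (k = 2.40 × 10⁻⁶ L mol⁻¹ s⁻¹)

**The tail.** At 15.0 d in the maple flask, target's half-life by its loss to over-reaction product was 0.64 d, shorter than the 2.7 d of starting material by its step into intermediate. Between 7.50 d and that time, in the maple flask, starting material fell at 0.316 d⁻¹ and target at 0.308 d⁻¹, beside my tail constant of 0.334 d⁻¹. In the neighbour charged with 1.9 M of first nucleophile, the constant's 0.662 % of feed stood against 0.781 % of starting material, and the share ended at 99.6 %.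

Readings and results come from a simulation for substances that don't exist; noise was put on by code.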